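I began with the easy step: gas enters the solution in proportion to its gap from saturation, so I asked what else in the flask holds still while the rest moves.

    gas phase ⇌ dissolved gas, rate k1*(csat - [dissolved gas]) (k1 = 0.0878 h⁻¹, csat = 28 mM)
    starting material + dissolved gas → target (k2 = 1.33 M⁻¹ h⁻¹)
    dissolved gas + target → over-reacted product (k3 = 1.72 M⁻¹ h⁻¹)
    2 dissolved gas → self-condensation product (k4 = 1.10 M⁻¹ h⁻¹)
    starting material + target → side product (k5 = 0.0104 M⁻¹ h⁻¹)
    target ⇌ isomer of the product (K6 = 0.477, k6 = 0.0406 h⁻¹)

starting material 0.17 M; gas phase 28 mM (held); time 10 d

* amount of target at 10 d, in percent of the starting material charged
* concentration of dissolved gas in solution at 10 d, in percent of saturation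

- a species is counted by the starting material in it: one side product counts as two
- a doubled species enters its step squared and goes two at a time
- at the start none of the gas is dissolved
- run time (flask): 10 d

At the first instants the flask held starting material and no dissolved gas. At the full charge dissolved gas has a half-life of 0.13 d against step 2, short against the 10 d of the run, so I froze it where transfer balances use, which against the full charge is 28.0% of saturation. Target and isomer of the product relax with a half-life of 0.230 d, so I froze their split as well: target is 67.7% of this pair, which I called the pool. I dropped step 5, which at the full charge gives target a half-life of 16 d, longer than the run.

In the middle of the run, starting material and pool compete for the same gas. I carried one number, a selectivity factor: the constant of over-reaction over the constant of formation, with target's share of the pool counted in, 0.876. The gas level cancels from this relation. The pool, as a fraction of the charge, is the fraction of starting material left raised to this factor, minus that fraction, divided by the factor's shortfall from unity.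

For the end I needed a mean gas level. I set the sink at half the charge and added self-condensation, which gave 38.5% of saturation. Over the run this reckoning left 3.19% of the starting material and a pool of 13.7%, so I reckoned target at 9.29%. For the end of the run I reckoned the first-order loss of dissolved gas through transfer and steps 2 and 3 at 0.122 h⁻¹. Adding step 4 at the gas level that this loss by itself allows gave 52.8% of saturation.

The forecast gave 10.5% and 56%, on the ground that "over-reaction at a similar rate burns down the target". Its target stood 1.2 percentage points above mine, and its dissolved gas 3.2 points above mine.

The flask gave 9.14% target and 55.3% of saturation, both inside the forecast's margins. With twice the coefficient of step 1, the same flask held 2.69% target, 7.8 points under the forecast. The factor 0.876, applied to the 3.3% of starting material left in the flask, gives 9.43% target. In the neighbouring flask charged with 0.10 M, 1.3% of starting material was left, and the same factor gives 5.01% target; that flask held 5.03%.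

Its constants come from no measurement, and the outcome is calculated.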